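**Retrosynthetic overview**

1. The target comes from a tetracyclic 3,3'-diketone, where NaBH4 sets both equatorial carbinols. Before that, ring B of the right half is hydrogenated, the left C6=C7/C8=CH2 diene is 1,4-reduced to the C7=C8 alkene with its C8 methyl group, and temporary C1/C1' ketones are removed.
2. Key disconnection: C5–C10 and C8–C9 of the left decalin, together with the same two bonds of the right decalin, by a double intramolecular Diels–Alder reaction of an acyclic bis-trienone. Rings A and B of both halves (all four rings) form in this one operation.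
3. Enabling feature: ring B (C5–C10) contains a two-carbon unit C9–C10 and a four-carbon unit C5–C6–C7–C8, linked by ring A (C1–C4) as a four-atom tether. H5 cis to the C10 methyl, and the C10 methyl cis to C11, is the endo adduct of an (E)-2-methyl enone activated through C1; C7=C8 with its methyl is a vinylallene one oxidation level up.
4. The bis-trienone comes from a symmetric C12 diketone (succinaldehyde plus two acyl ylides) and two aldehydes by two catalytic asymmetric aldol additions. The C3/C3' silyl ethers steer the cycloadditions and are reset at the end.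
5. Both aldehydes come from one (E)-vinyl iodide (Takai olefination of hydroxypivaldehyde) by Suzuki (propenyl) and Stille (allenyl) coupling.

Key step: step 10

Remark on locants: the tetracyclic compounds are named on a "bis-decalin" core. This is two 4,4,10-trimethyldecalins (C1–C10 left, C1'–C10' right) with C9 and C9' joined by the C11–C12 ethylene bridge, and C8 and C8' each carrying one further carbon. β is the face of the angular methyl group of the decalin in question. All of them have 5β-H, 9α-H, 10β-CH3 and 5'β-H, 9'α-H, 10'β-CH3.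

Assumption: the (R,R)-ProPhenol ligand is taken to deliver the (S) carbinols in steps 6 and 8. If the aldol sense or the facial sense of step 10 proves opposite, the (S,S) ligand is used and nothing else changes, because C3 and C3' are reset in steps 15 and 16.

**Route**

Step 1
Reactants: 1 2,5-dimethoxytetrahydrofuran; 2 3-(triphenylphosphoranylidene)butan-2-one
Product: 4 (3E,7E)-3,8-dimethyldeca-3,7-diene-2,9-dione, via succinaldehyde 3 (not isolated)
Conditions: 0.1 M aq. HCl, 70 °C; NaHCO3; then 2 (2.2 equiv), CH2Cl2/H2O, 40 °C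
Reagents that add atoms: none
Why: Acid hydrolysis of the cyclic bis-acetal frees succinaldehyde, and the double Wittig reaction of the stabilized acyl ylide should give both trisubstituted enones with (E) geometry, as is usual for stabilized ylides.

Step 2
Reactants: 5 3-hydroxy-2,2-dimethylpropanal (commercial dimer, which reverts to the monomer in solution); 6 iodoform
Product: 7 (E)-4-iodo-2,2-dimethylbut-3-en-1-ol
Conditions: CrCl2 (6 equiv), THF, 0 °C to rt
Reagents that add atoms: none
Why: Takai olefination through the geminal dichromium species formed from CHI3 and divalent chromium should convert the α-quaternary aldehyde into the (E)-vinyl iodide, and the free hydroxyl is tolerated.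

Step 3
Reactants: 7 (E)-4-iodo-2,2-dimethylbut-3-en-1-ol
Product: 8 (E)-4-iodo-2,2-dimethylbut-3-enal
Conditions: Dess–Martin periodinane, NaHCO3, CH2Cl2, 0 °C to rt
Reagents that add atoms: none
Why: Dess–Martin oxidation of the neopentyl primary alcohol should give the non-enolizable aldehyde without touching the vinyl iodide.

Step 4
Reactants: 8 (E)-4-iodo-2,2-dimethylbut-3-enal; 9 (E)-prop-1-en-1-ylboronic acid
Product: 10 (3E,5E)-2,2-dimethylhepta-3,5-dienal
Conditions: Pd(PPh3)4 (5 mol %), K2CO3, THF/H2O, 50 °C
Reagents that add atoms: none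
Why: Suzuki–Miyaura coupling proceeds with retention at both alkenyl partners, so the (E,E)-diene should form, and the non-enolizable aldehyde survives the mild base.

Step 5
Reactants: 8 (E)-4-iodo-2,2-dimethylbut-3-enal; 11 tributyl(propa-1,2-dien-1-yl)stannane
Product: 12 (E)-2,2-dimethylhepta-3,5,6-trienal
Conditions: Pd2(dba)3 (2.5 mol %), AsPh3 (10 mol %), DMF, rt to 40 °C
Reagents that add atoms: none
Why: Stille coupling should transfer the allenyl group to the vinyl iodide with retention of the (E) alkene and give the vinylallene.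

Step 6
Reactants: 4 (3E,7E)-3,8-dimethyldeca-3,7-diene-2,9-dione; 10 (3E,5E)-2,2-dimethylhepta-3,5-dienal
Product: 13 (3E,7E,11S,13E,15E)-11-hydroxy-3,8,12,12-tetramethylheptadeca-3,7,13,15-tetraene-2,9-dione
Conditions: Et2Zn (20 mol %), (R,R)-ProPhenol ligand (10 mol %), 4 Å MS, THF, 0 °C; diketone in threefold excess, surplus recovered
Reagents that add atoms: none
Why: In this direct aldol addition catalysed by the dinuclear zinc ProPhenol complex, one methyl ketone of the diketone (kept in excess so that only one end reacts) should add to the non-enolizable aldehyde in a plain addition that takes up every atom of both partners, and the chiral zinc pocket sets the carbinol (C3' of the target skeleton) as (S).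

Step 7
Reactants: 13 (3E,7E,11S,13E,15E)-11-hydroxy-3,8,12,12-tetramethylheptadeca-3,7,13,15-tetraene-2,9-dione
Product: 14 (3E,7E,11S,13E,15E)-3,8,12,12-tetramethyl-11-(triethylsilyloxy)heptadeca-3,7,13,15-tetraene-2,9-dione
Conditions: TESOTf, 2,6-lutidine, CH2Cl2, −78 °C
Reagents that add atoms: triethylsilyl trifluoromethanesulfonate, CC[Si](CC)(CC)OS(=O)(=O)C(F)(F)F
Why: Silylation of the hindered secondary alcohol with the silyl triflate and a hindered weak base is fast at low temperature and should leave the ketones and the diene untouched.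

Step 8
Reactants: 14 (3E,7E,11S,13E,15E)-3,8,12,12-tetramethyl-11-(triethylsilyloxy)heptadeca-3,7,13,15-tetraene-2,9-dione; 12 (E)-2,2-dimethylhepta-3,5,6-trienal
Product: 15 (4E,7S,10E,14E,18S,20E,22E)-7-hydroxy-6,6,10,15,19,19-hexamethyl-18-(triethylsilyloxy)tetracosa-1,2,4,10,14,20,22-heptaene-9,16-dione
Conditions: Et2Zn (20 mol %), (R,R)-ProPhenol ligand (10 mol %), 4 Å MS, THF, 0 °C; aldehyde in twofold excess
Reagents that add atoms: none
Why: The same zinc-ProPhenol direct aldol addition on the one remaining methyl ketone, with the allenyl aldehyde in excess to drive conversion, should set the second carbinol (C3) with the same (S) sense by catalyst control, again as a plain addition of the two partners.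

Step 9
Reactants: 15 (4E,7S,10E,14E,18S,20E,22E)-7-hydroxy-6,6,10,15,19,19-hexamethyl-18-(triethylsilyloxy)tetracosa-1,2,4,10,14,20,22-heptaene-9,16-dione
Product: 16 (4E,7S,10E,14E,18S,20E,22E)-6,6,10,15,19,19-hexamethyl-7,18-bis(triethylsilyloxy)tetracosa-1,2,4,10,14,20,22-heptaene-9,16-dione
Conditions: TESOTf, 2,6-lutidine, CH2Cl2, −78 °C
Reagents that add atoms: triethylsilyl trifluoromethanesulfonate, CC[Si](CC)(CC)OS(=O)(=O)C(F)(F)F
Why: Low-temperature silylation with the silyl triflate as in step 7 should protect the second carbinol and give the C2-like bis-trienone without touching the vinylallene.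

Step 10
Reactants: 16 (4E,7S,10E,14E,18S,20E,22E)-6,6,10,15,19,19-hexamethyl-7,18-bis(triethylsilyloxy)tetracosa-1,2,4,10,14,20,22-heptaene-9,16-dione
Product: 17 3β,3'β-bis(triethylsilyloxy)-8-methylidene-8'α-methyl-bis-decalin-6,6'-diene-1,1'-dione
Conditions: toluene (0.005 M), BHT (cat.), 120 °C, sealed tube
Reagents that add atoms: none
Why: Two thermal intramolecular Diels–Alder reactions run side by side, each a concerted suprafacial [4+2] cycloaddition of a C5=C6–C7=C8 diene (a vinylallene on the left, an (E,E)-diene on the right) onto the C9=C10 bond of an (E)-2-methyl enone; the closest known reaction types are the cyclization of 1,7,9-decatrien-3-ones to cis-fused octalones and the intramolecular Diels–Alder reaction of vinylallenes. Each ring B closes by the [4+2] cycloaddition itself, and each ring A closes at the same time as the six-membered tether ring (C10–C1–C2–C3–C4–C5) through the endo transition state in which the C1 carbonyl of the tether lies under the diene. That endo mode sets H5 cis to the C10 methyl (cis ring fusion), the (E) geometry of the enone places the C10 methyl cis to C11 at C9, and on the right the (E,E) geometry of the diene places the C8' methyl trans to C12. The absolute sense is relayed from C3 and C3': the OSiEt3 group should stay equatorial on the chair-like tether, whereas the other diene face would force it syn-axial to C6, so the (S) carbinols should give the 3β-silyloxy adducts of the configuration drawn. The step needs endo over exo selectivity and one diene face in each half; the conjugated ketone in the tether secures the first and the C3 silyl ether next to the C4 gem-dimethyl group the second, while the gem-dimethyl group also speeds ring closure. Site selectivity is not in question, because each diene reaches only its own enone through a four-atom tether.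

Step 11
Reactants: 17 3β,3'β-bis(triethylsilyloxy)-8-methylidene-8'α-methyl-bis-decalin-6,6'-diene-1,1'-dione
Product: 18 3β,3'β-dihydroxy-8-methylidene-8'α-methyl-bis-decalin-6,6'-diene-1,1'-dione bis(p-toluenesulfonylhydrazone)
Conditions: TsNHNH2 (3 equiv), PPTS (20 mol %), EtOH, 65 °C
Reagents that add atoms: p-toluenesulfonyl hydrazide, Cc1ccc(cc1)S(=O)(=O)NN
Why: Condensation of the two hindered C1/C1' ketones with the sulfonyl hydrazide under mild acid catalysis should give the bis(tosylhydrazone), and the same ethanolic acid solvolyses both triethylsilyl ethers without touching a stereocentre or the diene.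

Step 12
Reactants: 18 3β,3'β-dihydroxy-8-methylidene-8'α-methyl-bis-decalin-6,6'-diene-1,1'-dione bis(p-toluenesulfonylhydrazone)
Product: 19 8-methylidene-8'α-methyl-bis-decalin-6,6'-diene-3β,3'β-diol
Conditions: catecholborane (6 equiv), CHCl3, 0 °C to rt; then NaOAc·3H2O, 60 °C
Reagents that add atoms: none
Why: In this tosylhydrazone reduction, catecholborane adds hydride to each C=N bond and acetate-induced loss of sulfinate and N2 from the resulting diazene leaves a CH2 group, which should remove the temporary activating carbonyls without touching the alkenes.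

Step 13
Reactants: 19 8-methylidene-8'α-methyl-bis-decalin-6,6'-diene-3β,3'β-diol
Product: 20 8,8'α-dimethyl-bis-decalin-6',7-diene-3β,3'β-diol
Conditions: Li (6 equiv), t-BuOH (6 equiv), NH3(l)/THF, −78 °C; aqueous work-up
Reagents that add atoms: none
Why: In this Birch-type dissolving-metal reduction of the conjugated semicyclic diene, the radical anion should be protonated at the exocyclic CH2 and the resulting allyl anion at its less substituted terminus C6, so that 1,4-addition of hydrogen gives the C7=C8 alkene with the C8 methyl group while the isolated C6'=C7' alkene is inert.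

Step 14
Reactants: 20 8,8'α-dimethyl-bis-decalin-6',7-diene-3β,3'β-diol
Product: 21 8,8'α-dimethyl-bis-decalin-7-ene-3β,3'β-diol
Conditions: H2 (1 atm), RhCl(PPh3)3 (5 mol %), benzene/EtOH, rt
Reagents that add atoms: none
Why: Homogeneous hydrogenation with RhCl(PPh3)3 should reduce the cis-disubstituted C6'=C7' alkene and leave the hindered trisubstituted C7=C8 alkene, and no new stereocentre forms because C8' was set in step 10.

Step 15
Reactants: 21 8,8'α-dimethyl-bis-decalin-7-ene-3β,3'β-diol
Product: 22 8,8'α-dimethyl-bis-decalin-7-ene-3,3'-dione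
Conditions: Dess–Martin periodinane, NaHCO3, CH2Cl2, rt
Reagents that add atoms: none
Why: Dess–Martin oxidation of both hindered secondary alcohols should erase the C3/C3' configuration that served as the control element, without affecting the trisubstituted alkene.

Step 16
Reactants: 22 8,8'α-dimethyl-bis-decalin-7-ene-3,3'-dione
Product: 23 8,8'α-dimethyl-bis-decalin-7-ene-3α,3'α-diol, (3R,5S,9S,10R,3'R,5'S,8'R,9'S,10'R), the target
Conditions: NaBH4, MeOH/THF, 0 °C
Reagents that add atoms: none
Why: Borohydride reduction of each 4,4-dimethyl-3-ketone should follow the axial trajectory from the β face (the α face is flanked by the axial 4α-methyl group and by ring B), which gives the equatorial 3α and 3'α alcohols of the target.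

**Compound list**

1 | 2,5-dimethoxytetrahydrofuran | COC1CCC(OC)O1 | starting material
2 | 3-(triphenylphosphoranylidene)butan-2-one | CC(=O)C(C)=P(c1ccccc1)(c1ccccc1)c1ccccc1 | starting material
3 | succinaldehyde | O=CCCC=O | intermediate
4 | (3E,7E)-3,8-dimethyldeca-3,7-diene-2,9-dione | CC(=O)/C(C)=C/CC/C=C(\C)C(C)=O | intermediate
5 | 3-hydroxy-2,2-dimethylpropanal | CC(C)(CO)C=O | starting material
6 | iodoform | IC(I)I | starting material
7 | (E)-4-iodo-2,2-dimethylbut-3-en-1-ol | OCC(C)(C)/C=C/I | intermediate
8 | (E)-4-iodo-2,2-dimethylbut-3-enal | O=CC(C)(C)/C=C/I | intermediate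
9 | (E)-prop-1-en-1-ylboronic acid | C/C=C/B(O)O | starting material
10 | (3E,5E)-2,2-dimethylhepta-3,5-dienal | O=CC(C)(C)/C=C/C=C/C | intermediate
11 | tributyl(propa-1,2-dien-1-yl)stannane | C=C=C[Sn](CCCC)(CCCC)CCCC | starting material
12 | (E)-2,2-dimethylhepta-3,5,6-trienal | O=CC(C)(C)/C=C/C=C=C | intermediate
13 | (3E,7E,11S,13E,15E)-11-hydroxy-3,8,12,12-tetramethylheptadeca-3,7,13,15-tetraene-2,9-dione | CC(=O)/C(C)=C/CC/C=C(\C)C(=O)C[C@H](O)C(C)(C)/C=C/C=C/C | intermediate
14 | (3E,7E,11S,13E,15E)-3,8,12,12-tetramethyl-11-(triethylsilyloxy)heptadeca-3,7,13,15-tetraene-2,9-dione | CC(=O)/C(C)=C/CC/C=C(\C)C(=O)C[C@H](O[Si](CC)(CC)CC)C(C)(C)/C=C/C=C/C | intermediate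
15 | (4E,7S,10E,14E,18S,20E,22E)-7-hydroxy-6,6,10,15,19,19-hexamethyl-18-(triethylsilyloxy)tetracosa-1,2,4,10,14,20,22-heptaene-9,16-dione | C=C=C/C=C/C(C)(C)[C@@H](O)CC(=O)/C(C)=C/CC/C=C(\C)C(=O)C[C@H](O[Si](CC)(CC)CC)C(C)(C)/C=C/C=C/C | intermediate
16 | (4E,7S,10E,14E,18S,20E,22E)-6,6,10,15,19,19-hexamethyl-7,18-bis(triethylsilyloxy)tetracosa-1,2,4,10,14,20,22-heptaene-9,16-dione | C=C=C/C=C/C(C)(C)[C@@H](O[Si](CC)(CC)CC)CC(=O)/C(C)=C/CC/C=C(\C)C(=O)C[C@H](O[Si](CC)(CC)CC)C(C)(C)/C=C/C=C/C | intermediate
17 | 3β,3'β-bis(triethylsilyloxy)-8-methylidene-8'α-methyl-bis-decalin-6,6'-diene-1,1'-dione | C=C1C=C[C@@H]2C(C)(C)[C@@H](O[Si](CC)(CC)CC)CC(=O)[C@]2(C)[C@H]1CC[C@H]1[C@H](C)C=C[C@@H]2C(C)(C)[C@@H](O[Si](CC)(CC)CC)CC(=O)[C@@]21C | intermediate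
18 | 3β,3'β-dihydroxy-8-methylidene-8'α-methyl-bis-decalin-6,6'-diene-1,1'-dione bis(p-toluenesulfonylhydrazone) | C=C1C=C[C@@H]2C(C)(C)[C@@H](O)CC(=NNS(=O)(=O)c3ccc(C)cc3)[C@]2(C)[C@H]1CC[C@H]1[C@H](C)C=C[C@@H]2C(C)(C)[C@@H](O)CC(=NNS(=O)(=O)c3ccc(C)cc3)[C@@]21C | intermediate
19 | 8-methylidene-8'α-methyl-bis-decalin-6,6'-diene-3β,3'β-diol | C=C1C=C[C@@H]2C(C)(C)[C@@H](O)CC[C@]2(C)[C@H]1CC[C@H]1[C@H](C)C=C[C@@H]2C(C)(C)[C@@H](O)CC[C@@]21C | intermediate
20 | 8,8'α-dimethyl-bis-decalin-6',7-diene-3β,3'β-diol | CC1=CC[C@@H]2C(C)(C)[C@@H](O)CC[C@]2(C)[C@H]1CC[C@H]1[C@H](C)C=C[C@@H]2C(C)(C)[C@@H](O)CC[C@@]21C | intermediate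
21 | 8,8'α-dimethyl-bis-decalin-7-ene-3β,3'β-diol | CC1=CC[C@@H]2C(C)(C)[C@@H](O)CC[C@]2(C)[C@H]1CC[C@H]1[C@H](C)CC[C@@H]2C(C)(C)[C@@H](O)CC[C@@]21C | intermediate
22 | 8,8'α-dimethyl-bis-decalin-7-ene-3,3'-dione | CC1=CC[C@@H]2C(C)(C)C(=O)CC[C@]2(C)[C@H]1CC[C@H]1[C@H](C)CC[C@@H]2C(C)(C)C(=O)CC[C@@]21C | intermediate
23 | 8,8'α-dimethyl-bis-decalin-7-ene-3α,3'α-diol, (3R,5S,9S,10R,3'R,5'S,8'R,9'S,10'R) | CC1=CC[C@@H]2C(C)(C)[C@H](O)CC[C@]2(C)[C@H]1CC[C@H]1[C@H](C)CC[C@@H]2C(C)(C)[C@H](O)CC[C@@]21C | target

**Step count and risks**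

Total step count: 16. Longest linear sequence: 14 steps (steps 2, 3, 4, 6, 7, 8, 9, 10, 11, 12, 13, 14, 15, 16).

The three steps most likely to fail:

Step 10 (double cycloaddition). What may go wrong is an insufficient endo preference (trans-fused rings) or an insufficient facial bias from the C3/C3' silyl ethers, so that diastereomers multiply over the two ring closures. The vinylallene may also oligomerize before it cyclizes. The fallback runs the two cyclizations one after the other and sets out from 14. Promoted by Me2AlCl (CH2Cl2, −78 to −20 °C), its trienone arm alone would close to the right-hand bicycle 1'-oxo-3'β-(triethylsilyloxy)-8'α-methyl-octalin carrying the (E)-4-methyl-5-oxohex-3-enyl chain at C9', F1, which would be purified from its diastereomers. Zinc-ProPhenol aldol addition of F1 to 12 would give the vinylallene hydroxy ketone F2, silylation (TESOTf, 2,6-lutidine) the bis(triethylsilyl ether) F3, and a single thermal cycloaddition of its vinylallene arm (toluene, 110 °C) would close the left half and come back to the route at 17.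

Step 13 (1,4-reduction of the semicyclic diene). What may go wrong is competing 1,2-reduction (protonation of the allyl anion at C8) or incomplete conversion. The fallback replaces the one-step electron-transfer reduction by a polar two-step sequence and sets out from 19. HCl (1 equiv, Et2O, −78 °C) would add to the diene by protonation of the exocyclic CH2 to give the tertiary allylic chloride 8-chloro-8,8'α-dimethyl-bis-decalin-6,6'-diene-3β,3'β-diol F4 (C8 epimers, in equilibrium with the C6 allylic isomer). LiBHEt3 (THF, 0 °C) would then deliver hydride to the less hindered allylic terminus C6 with loss of chloride (SN2' on the tertiary, SN2 on the secondary chloride), so that both isomers converge on 20.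

Step 12 (removal of the C1/C1' carbonyls). What may go wrong is incomplete hydride delivery to the hindered α-quaternary hydrazones, or elimination toward C2 in place of reduction. The fallback removes the oxygen by a radical route and sets out from 17. NaBH4 (MeOH, 0 °C) would reduce both ketones to 3β,3'β-bis(triethylsilyloxy)-8-methylidene-8'α-methyl-bis-decalin-6,6'-diene-1,1'-diol F5 (C1/C1' configuration immaterial). NaH, CS2 and MeI would give the bis(S-methyl xanthate) F6, and Barton–McCombie deoxygenation (Bu3SnH, AIBN, toluene, 90 °C) the bis(silyl ether) 3β,3'β-bis(triethylsilyloxy)-8-methylidene-8'α-methyl-bis-decalin-6,6'-diene F7. PPTS in EtOH would remove the silyl groups and come back to the route at 19.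

**Further compounds**

F1 | step 10 | 1'-oxo-3'β-(triethylsilyloxy)-8'α-methyl-octalin (C6'=C7') with the (E)-4-methyl-5-oxohex-3-enyl chain at C9' | CC(=O)/C(C)=C/CC[C@H]1[C@H](C)C=C[C@@H]2C(C)(C)[C@@H](O[Si](CC)(CC)CC)CC(=O)[C@@]21C
F2 | step 10 | aldol adduct of F1 and 12 (7S carbinol, vinylallene arm) | C=C=C/C=C/C(C)(C)[C@@H](O)CC(=O)/C(C)=C/CC[C@H]1[C@H](C)C=C[C@@H]2C(C)(C)[C@@H](O[Si](CC)(CC)CC)CC(=O)[C@@]21C
F3 | step 10 | triethylsilyl ether of F2 | C=C=C/C=C/C(C)(C)[C@@H](O[Si](CC)(CC)CC)CC(=O)/C(C)=C/CC[C@H]1[C@H](C)C=C[C@@H]2C(C)(C)[C@@H](O[Si](CC)(CC)CC)CC(=O)[C@@]21C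
F4 | step 13 | 8-chloro-8,8'α-dimethyl-bis-decalin-6,6'-diene-3β,3'β-diol (C8 epimers) | CC1(Cl)C=C[C@@H]2C(C)(C)[C@@H](O)CC[C@]2(C)[C@H]1CC[C@H]1[C@H](C)C=C[C@@H]2C(C)(C)[C@@H](O)CC[C@@]21C
F5 | step 12 | 3β,3'β-bis(triethylsilyloxy)-8-methylidene-8'α-methyl-bis-decalin-6,6'-diene-1,1'-diol (C1/C1' epimers) | C=C1C=C[C@@H]2C(C)(C)[C@@H](O[Si](CC)(CC)CC)CC(O)[C@]2(C)[C@H]1CC[C@H]1[C@H](C)C=C[C@@H]2C(C)(C)[C@@H](O[Si](CC)(CC)CC)CC(O)[C@@]21C
F6 | step 12 | bis(S-methyl xanthate) of F5 | C=C1C=C[C@@H]2C(C)(C)[C@@H](O[Si](CC)(CC)CC)CC(OC(=S)SC)[C@]2(C)[C@H]1CC[C@H]1[C@H](C)C=C[C@@H]2C(C)(C)[C@@H](O[Si](CC)(CC)CC)CC(OC(=S)SC)[C@@]21C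
F7 | step 12 | 3β,3'β-bis(triethylsilyloxy)-8-methylidene-8'α-methyl-bis-decalin-6,6'-diene | C=C1C=C[C@@H]2C(C)(C)[C@@H](O[Si](CC)(CC)CC)CC[C@]2(C)[C@H]1CC[C@H]1[C@H](C)C=C[C@@H]2C(C)(C)[C@@H](O[Si](CC)(CC)CC)CC[C@@]21C
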